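**Retrosynthetic overview**
1. Target ⇐ MOM removal, oxidation-state adjustment and benzylic deoxygenation of carbinol 39, which is made five steps from the end by adding the aryllithium from bromide 37 to the neopentyl aldehyde 24 (two halves of similar size).
2. 24 ⇐ [2,3]-Wittig–Still shift of allylic alcohol 19: the C-4 carbinol transfers its chirality to the C-3 quaternary centre and moves the alkene to C-3a/C-4.
3. 19 ⇐ ring-closing metathesis and hydrogenation of diene 17 ⇐ anti-selective allylboration of cyclopentene carbaldehyde 10 with allylboronate 16 (second convergent union).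
4. 10 ⇐ isoprene + acrolein (Diels–Alder sets C-8a), Cu-catalysed SN2′ methylation (sets C-8), epoxide cleavage, aldol ring contraction; 16 ⇐ 2-methylbut-3-yn-2-ol; 37 ⇐ resorcinol (Ir C–H borylation/oxidation, two directed lithiations, bromination).
5. Ring order: sacrificial cyclohexene ([4+2], step 1) → five-membered ring (aldol, step 8) → seven-membered ring (RCM, step 14); the arene is carried from resorcinol.

Assumption: in every catalyst-controlled step the catalyst antipode that gives the drawn configuration is used (both antipodes are available); bicyclic compounds carry azulene locants (C-3 quaternary carbon, C-5 side chain, C-8 methyl, C-8a ring-fusion CH).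

**Step 1**
Reactants: 1 isoprene; 2 acrolein
Product: 3 (1S)-4-methylcyclohex-3-ene-1-carbaldehyde
Conditions: 5-benzyl-2,2,3-trimethylimidazolidin-4-one·HCl (20 mol %), MeNO2/H2O 95:5, 0 °C
Reagents that add atoms: none
Why: Organocatalytic iminium Diels–Alder reaction gives the para adduct, the catalyst shielding one face of the acrolein iminium to set the (S) centre (future C-8a).

**Step 2**
Reactants: 3 (1S)-4-methylcyclohex-3-ene-1-carbaldehyde
Product: 4 ethyl (2E)-3-[(1S)-4-methylcyclohex-3-en-1-yl]prop-2-enoate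
Conditions: Ph3P=CHCO2Et, CH2Cl2, rt
Reagents that add atoms: ethyl (triphenylphosphoranylidene)acetate, CCOC(=O)C=P(c1ccccc1)(c1ccccc1)c1ccccc1
Why: Wittig olefination with a stabilised ylide is E-selective and base-free, so the α-stereocentre is not epimerised.

**Step 3**
Reactants: 4 ethyl (2E)-3-[(1S)-4-methylcyclohex-3-en-1-yl]prop-2-enoate
Product: 5 (2E)-3-[(1S)-4-methylcyclohex-3-en-1-yl]prop-2-en-1-ol
Conditions: i-Bu2AlH (2.2 equiv), CH2Cl2, −78 → 0 °C
Reagents that add atoms: none
Why: 1,2-Hydride reduction of the enoate by the aluminium hydride gives the allylic alcohol without touching either alkene.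

**Step 4**
Reactants: 5 (2E)-3-[(1S)-4-methylcyclohex-3-en-1-yl]prop-2-en-1-ol
Product: 6 (4S)-4-[(1E)-3-bromoprop-1-en-1-yl]-1-methylcyclohex-1-ene
Conditions: CBr4, PPh3, CH2Cl2, 0 °C
Reagents that add atoms: carbon tetrabromide, BrC(Br)(Br)Br
Why: Appel bromination replaces the primary allylic hydroxyl by SN2 without allylic transposition, giving the clean (E)-primary bromide.

**Step 5**
Reactants: 6 (4S)-4-[(1E)-3-bromoprop-1-en-1-yl]-1-methylcyclohex-1-ene
Product: 7 (4S)-4-[(2R)-but-3-en-2-yl]-1-methylcyclohex-1-ene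
Conditions: MeMgBr (1.2 equiv), CuBr·SMe2 (1 mol %), Taniaphos (C43H39FeNP2, 1.2 mol %), CH2Cl2, −75 °C
Reagents that add atoms: methylmagnesium bromide, C[Mg]Br
Why: Copper-catalysed asymmetric allylic alkylation (SN2′): the chiral monovalent copper methyl complex attacks the γ-carbon, creating the (R) methyl-bearing centre (future C-8) and a terminal vinyl group under catalyst control.

**Step 6**
Reactants: 7 (4S)-4-[(2R)-but-3-en-2-yl]-1-methylcyclohex-1-ene
Product: 8 (4S)-4-[(2R)-but-3-en-2-yl]-1-methyl-7-oxabicyclo[4.1.0]heptane (both epoxide faces)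
Conditions: mCPBA (1.05 equiv), NaHCO3, CH2Cl2, 0 °C
Reagents that add atoms: 3-chloroperoxybenzoic acid, O=C(OO)c1cccc(Cl)c1
Why: Prilezhaev epoxidation is chemoselective for the electron-rich trisubstituted ring alkene over the monosubstituted vinyl group; the epoxide configuration is irrelevant.

**Step 7**
Reactants: 8 epoxide
Product: 9 (3S)-3-[(2R)-but-3-en-2-yl]-6-oxoheptanal
Conditions: H5IO6 (1.2 equiv), THF/H2O, 0 °C → rt
Reagents that add atoms: water, O
Why: Periodic acid hydrolyses the epoxide and cleaves the resulting glycol (Malaprade-type cleavage) to the keto-aldehyde, leaving the vinyl group and both stereocentres (β to the carbonyls) untouched.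

**Step 8**
Reactants: 9 (3S)-3-[(2R)-but-3-en-2-yl]-6-oxoheptanal
Product: 10 (5R)-5-[(2R)-but-3-en-2-yl]-2-methylcyclopent-1-ene-1-carbaldehyde
Conditions: piperidine (0.2 equiv), AcOH (0.2 equiv), benzene, 80 °C
Reagents that add atoms: none
Why: Intramolecular enamine aldol condensation (aldehyde α-carbon onto the methyl ketone) closes the five-membered ring as the tetrasubstituted enal; neither stereocentre is enolisable.

**Step 9**
Reactants: 11 2-methylbut-3-yn-2-ol
Product: 12 3-(methoxymethoxy)-3-methylbut-1-yne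
Conditions: MOMCl, i-Pr2NEt, CH2Cl2, 0 °C → rt
Reagents that add atoms: chloromethyl methyl ether, COCCl
Why: Williamson-type acetalisation protects the tertiary alcohol as a base-stable MOM ether that cannot migrate or ionise in later steps.

**Step 10**
Reactants: 12 3-(methoxymethoxy)-3-methylbut-1-yne
Product: 14 4-(methoxymethoxy)-4-methylpent-2-yn-1-ol, via lithium acetylide 13 (not isolated)
Conditions: n-BuLi, THF, −78 °C; (CH2O)n, −78 °C → rt
Reagents that add atoms: formaldehyde (as paraformaldehyde), C=O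
Why: Acetylide addition to formaldehyde gives the propargylic alcohol.

**Step 11**
Reactants: 14 4-(methoxymethoxy)-4-methylpent-2-yn-1-ol
Product: 15 (2E)-4-(methoxymethoxy)-4-methylpent-2-en-1-ol
Conditions: NaAlH2(OCH2CH2OMe)2, THF, 0 °C → rt
Reagents that add atoms: none
Why: Hydroxyl-directed trans-hydroalumination of the propargylic alcohol followed by protonolysis gives only the (E)-allylic alcohol.

**Step 12**
Reactants: 15 (2E)-4-(methoxymethoxy)-4-methylpent-2-en-1-ol
Product: 16 2-[(2E)-4-(methoxymethoxy)-4-methylpent-2-en-1-yl]-4,4,5,5-tetramethyl-1,3,2-dioxaborolane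
Conditions: B2pin2, [Pd(MeCN)4](BF4)2 (5 mol %), DMSO/MeOH, 40 °C
Reagents that add atoms: bis(pinacolato)diboron, CC1(C)OB(B2OC(C)(C)C(C)(C)O2)OC1(C)C
Why: Palladium-catalysed allylic C–OH borylation through a π-allyl intermediate places boron at the unhindered terminus and keeps the E geometry.

**Step 13**
Reactants: 10 (5R)-5-[(2R)-but-3-en-2-yl]-2-methylcyclopent-1-ene-1-carbaldehyde; 16 allylboronate
Product: 17 (1R,2R)-1-{(5R)-5-[(2R)-but-3-en-2-yl]-2-methylcyclopent-1-en-1-yl}-2-[2-(methoxymethoxy)propan-2-yl]but-3-en-1-ol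
Conditions: (R)-TRIP [3,3′-bis(2,4,6-triisopropylphenyl)-1,1′-binaphthyl-2,2′-diyl hydrogen phosphate] (5 mol %), 4 Å MS, toluene, −30 °C → rt; aq. NaOH work-up
Reagents that add atoms: none
Why: Phosphoric-acid-catalysed allylboration through a Zimmerman–Traxler chair: the (E)-boronate gives the anti adduct and the chiral phosphate selects the aldehyde face, setting the carbinol (future C-4, R) and the side-chain centre (C-5, R).

**Step 14**
Reactants: 17 homoallylic alcohol
Product: 18 (4R,5R,8R,8aR)-5-[2-(methoxymethoxy)propan-2-yl]-3,8-dimethyl-1,2,4,5,8,8a-hexahydroazulen-4-ol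
Conditions: second-generation Grubbs catalyst (5 mol %), CH2Cl2 (5 mM), 40 °C
Reagents that add atoms: none
Why: Ring-closing metathesis of the two monosubstituted vinyl groups closes the seven-membered ring (the tetrasubstituted alkene is inert), and the anti adduct becomes the cis-4-hydroxy-5-alkyl cycloheptene.

**Step 15**
Reactants: 18 hexahydroazulenol
Product: 19 (4R,5R,8R,8aR)-5-[2-(methoxymethoxy)propan-2-yl]-3,8-dimethyl-1,2,4,5,6,7,8,8a-octahydroazulen-4-ol
Conditions: H2 (4 atm), RhCl(PPh3)3 (10 mol %), benzene, rt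
Reagents that add atoms: none
Why: Homogeneous hydrogenation with Wilkinson's catalyst reduces the cis-disubstituted C-6/C-7 alkene and leaves the tetrasubstituted allylic alkene untouched.

**Step 16**
Reactants: 19 allylic alcohol
Product: 21 tributyl({[(4R,5R,8R,8aR)-5-[2-(methoxymethoxy)propan-2-yl]-3,8-dimethyl-1,2,4,5,6,7,8,8a-octahydroazulen-4-yl]oxy}methyl)stannane, via potassium alkoxide 20 (not isolated)
Conditions: KH, THF, 0 °C; Bu3SnCH2I, rt
Reagents that add atoms: tributyl(iodomethyl)stannane, CCCC[Sn](CCCC)(CCCC)CI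
Why: Williamson etherification of the secondary allylic alkoxide with the reactive α-stannyl iodide installs the Still precursor; the MOM ether cannot migrate under these basic conditions.

**Step 17**
Reactants: 21 stannylmethyl ether
Product: 23 [(3S,5R,8R,8aR)-5-[2-(methoxymethoxy)propan-2-yl]-3,8-dimethyl-1,2,3,5,6,7,8,8a-octahydroazulen-3-yl]methanol, via α-alkoxymethyllithium 22 (not isolated)
Conditions: n-BuLi, THF, −78 → −40 °C; aq. NH4Cl
Reagents that add atoms: none
Why: [2,3]-Wittig–Still rearrangement: the carbanion from tin–lithium exchange migrates suprafacially from O-4 to C-3 on the face of the pseudoaxial C-4–O bond (cis to the C-5 side chain and to H-8a), creating the quaternary centre and moving the alkene to C-3a/C-4.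

**Step 18**
Reactants: 23 neopentyl alcohol
Product: 24 (3S,5R,8R,8aR)-5-[2-(methoxymethoxy)propan-2-yl]-3,8-dimethyl-1,2,3,5,6,7,8,8a-octahydroazulene-3-carbaldehyde
Conditions: Dess–Martin periodinane, NaHCO3, CH2Cl2, 0 °C → rt
Reagents that add atoms: none
Why: Dess–Martin oxidation gives the aldehyde, which has a quaternary α-carbon and so cannot epimerise or move into conjugation.

**Step 19**
Reactants: 25 resorcinol
Product: 26 1,3-bis(methoxymethoxy)benzene
Conditions: MOMCl (2.5 equiv), i-Pr2NEt, CH2Cl2, 0 °C → rt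
Reagents that add atoms: chloromethyl methyl ether, COCCl
Why: O-Alkylation protects both phenols as MOM ethers, which later direct ortho-lithiation.

**Step 20**
Reactants: 26 1,3-bis(methoxymethoxy)benzene
Product: 27 2-[3,5-bis(methoxymethoxy)phenyl]-4,4,5,5-tetramethyl-1,3,2-dioxaborolane
Conditions: B2pin2 (0.55 equiv), [Ir(OMe)(cod)]2 (1.5 mol %), dtbpy (3 mol %), hexane, 80 °C
Reagents that add atoms: bis(pinacolato)diboron, CC1(C)OB(B2OC(C)(C)C(C)(C)O2)OC1(C)C
Why: Sterically controlled iridium-catalysed C–H borylation functionalises the only position not ortho to a substituent (C-5).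

**Step 21**
Reactants: 27 arylboronate
Product: 28 3,5-bis(methoxymethoxy)phenol
Conditions: H2O2 (30 % aq.), NaOH, THF, 0 °C
Reagents that add atoms: hydrogen peroxide, OO
Why: Oxidative 1,2-aryl migration from boron to oxygen (boronate oxidation) installs the third phloroglucinol oxygen.

**Step 22**
Reactants: 28 3,5-bis(methoxymethoxy)phenol
Product: 29 1,3,5-tris(methoxymethoxy)benzene
Conditions: MOMCl, i-Pr2NEt, CH2Cl2, rt
Reagents that add atoms: chloromethyl methyl ether, COCCl
Why: O-Alkylation gives the C3-symmetric tris-MOM ether in which every ring C–H lies between two directing groups.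

**Step 23**
Reactants: 29 1,3,5-tris(methoxymethoxy)benzene; 30 3-methylbutanal
Product: 32 3-methyl-1-[2,4,6-tris(methoxymethoxy)phenyl]butan-1-ol (racemic), via aryllithium 31 (not isolated)
Conditions: n-BuLi, THF, 0 °C; then 30, −78 °C → rt
Reagents that add atoms: none
Why: Directed ortho-metalation between two MOM ethers followed by addition to the aldehyde; the new carbinol centre is later oxidised, so its configuration does not matter.

**Step 24**
Reactants: 32 benzylic alcohol
Product: 33 tert-butyl(dimethyl){3-methyl-1-[2,4,6-tris(methoxymethoxy)phenyl]butoxy}silane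
Conditions: TBSOTf, 2,6-lutidine, CH2Cl2, 0 °C
Reagents that add atoms: tert-butyldimethylsilyl trifluoromethanesulfonate, CC(C)(C)[Si](C)(C)OS(=O)(=O)C(F)(F)F
Why: Silylation with the triflate protects the hindered secondary benzylic alcohol as the masked isovaleryl group.

**Step 25**
Reactants: 33 silyl ether
Product: 35 [3-{1-[(tert-butyldimethylsilyl)oxy]-3-methylbutyl}-2,4,6-tris(methoxymethoxy)phenyl]methanol, via aryllithium 34 (not isolated)
Conditions: n-BuLi, TMEDA, THF, 0 °C; (CH2O)n, rt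
Reagents that add atoms: formaldehyde (as paraformaldehyde), C=O
Why: A second directed ortho-metalation (two equivalent sites) and hydroxymethylation introduce the masked formyl carbon.

**Step 26**
Reactants: 35 benzyl alcohol
Product: 36 bis-silyl ether: 1-{[(tert-butyldimethylsilyl)oxy]methyl}-3-{1-[(tert-butyldimethylsilyl)oxy]-3-methylbutyl}-2,4,6-tris(methoxymethoxy)benzene
Conditions: TBSCl, imidazole, DMF, rt
Reagents that add atoms: tert-butyldimethylsilyl chloride, CC(C)(C)[Si](C)(C)Cl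
Why: Silylation of the primary benzylic alcohol.

**Step 27**
Reactants: 36 bis-silyl ether
Product: 37 1-bromo-3-{[(tert-butyldimethylsilyl)oxy]methyl}-5-{1-[(tert-butyldimethylsilyl)oxy]-3-methylbutyl}-2,4,6-tris(methoxymethoxy)benzene
Conditions: NBS, MeCN, 0 °C, dark
Reagents that add atoms: N-bromosuccinimide, O=C1CCC(=O)N1Br
Why: Electrophilic aromatic bromination of the last, strongly activated ring position.

**Step 28**
Reactants: 37 aryl bromide; 24 aldehyde
Product: 39 carbinol: [3-{[(tert-butyldimethylsilyl)oxy]methyl}-5-{1-[(tert-butyldimethylsilyl)oxy]-3-methylbutyl}-2,4,6-tris(methoxymethoxy)phenyl][(3S,5R,8R,8aR)-5-[2-(methoxymethoxy)propan-2-yl]-3,8-dimethyl-1,2,3,5,6,7,8,8a-octahydroazulen-3-yl]methanol (epimers at both benzylic carbinol carbons), via aryllithium 38 (not isolated)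
Conditions: 37, t-BuLi (2.1 equiv), THF, −78 °C; then 24, −78 → −30 °C
Reagents that add atoms: none
Why: Bromine–lithium exchange and 1,2-addition of the aryllithium to the non-enolisable neopentyl aldehyde join the two halves; the new carbinol centre is removed in step 30.

**Step 29**
Reactants: 39 carbinol
Product: 42 O-alkyl S-methyl dithiocarbonate (xanthate) of 39, via sodium alkoxide 40 (not isolated), via sodium xanthate 41 (not isolated)
Conditions: NaH, THF, 0 °C → rt; CS2; then MeI
Reagents that add atoms: carbon disulfide, S=C=S; iodomethane, CI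
Why: Xanthate formation is chosen because the small CS2 still reaches the very hindered alkoxide; the carbinol carbon has no β-hydrogen, so Chugaev elimination is impossible.

**Step 30**
Reactants: 42 xanthate
Product: 43 1-{[(tert-butyldimethylsilyl)oxy]methyl}-3-{1-[(tert-butyldimethylsilyl)oxy]-3-methylbutyl}-5-{[(3R,5R,8R,8aR)-5-[2-(methoxymethoxy)propan-2-yl]-3,8-dimethyl-1,2,3,5,6,7,8,8a-octahydroazulen-3-yl]methyl}-2,4,6-tris(methoxymethoxy)benzene
Conditions: Bu3SnH (0.3 M), AIBN, toluene, 100 °C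
Reagents that add atoms: none
Why: Barton–McCombie radical deoxygenation through the benzylic radical gives the benzylic CH2 without disturbing the silyl and MOM ethers; the high stannane concentration traps the radical before it can add to the neighbouring alkene.

**Step 31**
Reactants: 43 bis-silyl ether
Product: 44 diol: 1-[3-(hydroxymethyl)-5-{[(3R,5R,8R,8aR)-5-[2-(methoxymethoxy)propan-2-yl]-3,8-dimethyl-1,2,3,5,6,7,8,8a-octahydroazulen-3-yl]methyl}-2,4,6-tris(methoxymethoxy)phenyl]-3-methylbutan-1-ol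
Conditions: Bu4NF, THF, 0 → 40 °C
Reagents that add atoms: none
Why: Fluoride-mediated desilylation frees both benzylic alcohols while all MOM ethers stay in place.

**Step 32**
Reactants: 44 diol
Product: 45 3-{[(3R,5R,8R,8aR)-5-[2-(methoxymethoxy)propan-2-yl]-3,8-dimethyl-1,2,3,5,6,7,8,8a-octahydroazulen-3-yl]methyl}-2,4,6-tris(methoxymethoxy)-5-(3-methylbutanoyl)benzaldehyde
Conditions: Dess–Martin periodinane (3 equiv), NaHCO3, CH2Cl2, rt
Reagents that add atoms: none
Why: Double Dess–Martin oxidation turns the primary benzylic alcohol into the aldehyde and the secondary one into the isovaleryl ketone under neutral conditions.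

**Step 33**
Reactants: 45 tetra-MOM ether
Product: 46 target, 2,4,6-trihydroxy-3-{[(3R,5R,8R,8aR)-5-(2-hydroxypropan-2-yl)-3,8-dimethyl-1,2,3,5,6,7,8,8a-octahydroazulen-3-yl]methyl}-5-(3-methylbutanoyl)benzaldehyde
Conditions: HCl (3 M aq.)/MeOH/THF, 40 °C
Reagents that add atoms: none
Why: Acid-catalysed acetal exchange (methanolysis) removes the three aryl MOM ethers (each ortho to a carbonyl) and the tertiary MOM ether; the mild temperature spares the tertiary alcohol and the alkene.

**Compound list**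
1 | isoprene (2-methylbuta-1,3-diene) | C=CC(C)=C | starting material
2 | acrolein (prop-2-enal) | C=CC=O | starting material
3 | (1S)-4-methylcyclohex-3-ene-1-carbaldehyde | O=C[C@@H]1CC=C(C)CC1 | intermediate
4 | ethyl (2E)-3-[(1S)-4-methylcyclohex-3-en-1-yl]prop-2-enoate | CCOC(=O)/C=C/[C@@H]1CC=C(C)CC1 | intermediate
5 | (2E)-3-[(1S)-4-methylcyclohex-3-en-1-yl]prop-2-en-1-ol | OC/C=C/[C@@H]1CC=C(C)CC1 | intermediate
6 | (4S)-4-[(1E)-3-bromoprop-1-en-1-yl]-1-methylcyclohex-1-ene | BrC/C=C/[C@@H]1CC=C(C)CC1 | intermediate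
7 | (4S)-4-[(2R)-but-3-en-2-yl]-1-methylcyclohex-1-ene | C=C[C@@H](C)[C@@H]1CC=C(C)CC1 | intermediate
8 | (4S)-4-[(2R)-but-3-en-2-yl]-1-methyl-7-oxabicyclo[4.1.0]heptane (both epoxide faces) | C=C[C@@H](C)[C@@H]1CC2OC2(C)CC1 | intermediate
9 | (3S)-3-[(2R)-but-3-en-2-yl]-6-oxoheptanal | C=C[C@@H](C)[C@H](CC=O)CCC(C)=O | intermediate
10 | (5R)-5-[(2R)-but-3-en-2-yl]-2-methylcyclopent-1-ene-1-carbaldehyde | C=C[C@@H](C)[C@H]1CCC(C)=C1C=O | intermediate
11 | 2-methylbut-3-yn-2-ol | C#CC(C)(C)O | starting material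
12 | 3-(methoxymethoxy)-3-methylbut-1-yne | C#CC(C)(C)OCOC | intermediate
13 | lithium acetylide of 12 | [Li]C#CC(C)(C)OCOC | intermediate (not isolated)
14 | 4-(methoxymethoxy)-4-methylpent-2-yn-1-ol | OCC#CC(C)(C)OCOC | intermediate
15 | (2E)-4-(methoxymethoxy)-4-methylpent-2-en-1-ol | OC/C=C/C(C)(C)OCOC | intermediate
16 | 2-[(2E)-4-(methoxymethoxy)-4-methylpent-2-en-1-yl]-4,4,5,5-tetramethyl-1,3,2-dioxaborolane | CC1(C)OB(C/C=C/C(C)(C)OCOC)OC1(C)C | intermediate
17 | (1R,2R)-1-{(5R)-5-[(2R)-but-3-en-2-yl]-2-methylcyclopent-1-en-1-yl}-2-[2-(methoxymethoxy)propan-2-yl]but-3-en-1-ol | C=C[C@@H](C)[C@H]1CCC(C)=C1[C@H](O)[C@@H](C=C)C(C)(C)OCOC | intermediate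
18 | (4R,5R,8R,8aR)-5-[2-(methoxymethoxy)propan-2-yl]-3,8-dimethyl-1,2,4,5,8,8a-hexahydroazulen-4-ol | C[C@@H]1C=C[C@@H](C(C)(C)OCOC)[C@@H](O)C2=C(C)CC[C@H]12 | intermediate
19 | (4R,5R,8R,8aR)-5-[2-(methoxymethoxy)propan-2-yl]-3,8-dimethyl-1,2,4,5,6,7,8,8a-octahydroazulen-4-ol | C[C@@H]1CC[C@@H](C(C)(C)OCOC)[C@@H](O)C2=C(C)CC[C@H]12 | intermediate
20 | potassium alkoxide of 19 | C[C@@H]1CC[C@@H](C(C)(C)OCOC)[C@@H]([O-])C2=C(C)CC[C@H]12.[K+] | intermediate (not isolated)
21 | (tributylstannyl)methyl ether of 19 | C[C@@H]1CC[C@@H](C(C)(C)OCOC)[C@@H](OC[Sn](CCCC)(CCCC)CCCC)C2=C(C)CC[C@H]12 | intermediate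
22 | lithiomethyl ether of 19 | C[C@@H]1CC[C@@H](C(C)(C)OCOC)[C@@H](OC[Li])C2=C(C)CC[C@H]12 | intermediate (not isolated)
23 | [(3S,5R,8R,8aR)-5-[2-(methoxymethoxy)propan-2-yl]-3,8-dimethyl-1,2,3,5,6,7,8,8a-octahydroazulen-3-yl]methanol | C[C@@H]1CC[C@@H](C(C)(C)OCOC)C=C2[C@@](C)(CO)CC[C@H]12 | intermediate
24 | (3S,5R,8R,8aR)-5-[2-(methoxymethoxy)propan-2-yl]-3,8-dimethyl-1,2,3,5,6,7,8,8a-octahydroazulene-3-carbaldehyde | C[C@@H]1CC[C@@H](C(C)(C)OCOC)C=C2[C@@](C)(C=O)CC[C@H]12 | intermediate
25 | resorcinol | Oc1cccc(O)c1 | starting material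
26 | 1,3-bis(methoxymethoxy)benzene | COCOc1cccc(OCOC)c1 | intermediate
27 | 2-[3,5-bis(methoxymethoxy)phenyl]-4,4,5,5-tetramethyl-1,3,2-dioxaborolane | COCOc1cc(OCOC)cc(B2OC(C)(C)C(C)(C)O2)c1 | intermediate
28 | 3,5-bis(methoxymethoxy)phenol | COCOc1cc(O)cc(OCOC)c1 | intermediate
29 | 1,3,5-tris(methoxymethoxy)benzene | COCOc1cc(OCOC)cc(OCOC)c1 | intermediate
30 | 3-methylbutanal | CC(C)CC=O | starting material
31 | 2,4,6-tris(methoxymethoxy)phenyllithium | [Li]c1c(OCOC)cc(OCOC)cc1OCOC | intermediate (not isolated)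
32 | 3-methyl-1-[2,4,6-tris(methoxymethoxy)phenyl]butan-1-ol (racemic) | COCOc1cc(OCOC)c(C(O)CC(C)C)c(OCOC)c1 | intermediate
33 | tert-butyl(dimethyl){3-methyl-1-[2,4,6-tris(methoxymethoxy)phenyl]butoxy}silane (racemic) | COCOc1cc(OCOC)c(C(CC(C)C)O[Si](C)(C)C(C)(C)C)c(OCOC)c1 | intermediate
34 | aryllithium from 33 (lithium between two MOM ethers) | COCOc1cc(OCOC)c(C(CC(C)C)O[Si](C)(C)C(C)(C)C)c(OCOC)c1[Li] | intermediate (not isolated)
35 | [3-{1-[(tert-butyldimethylsilyl)oxy]-3-methylbutyl}-2,4,6-tris(methoxymethoxy)phenyl]methanol (racemic) | COCOc1cc(OCOC)c(C(CC(C)C)O[Si](C)(C)C(C)(C)C)c(OCOC)c1CO | intermediate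
36 | 1-{[(tert-butyldimethylsilyl)oxy]methyl}-3-{1-[(tert-butyldimethylsilyl)oxy]-3-methylbutyl}-2,4,6-tris(methoxymethoxy)benzene (racemic) | COCOc1cc(OCOC)c(C(CC(C)C)O[Si](C)(C)C(C)(C)C)c(OCOC)c1CO[Si](C)(C)C(C)(C)C | intermediate
37 | 1-bromo-3-{[(tert-butyldimethylsilyl)oxy]methyl}-5-{1-[(tert-butyldimethylsilyl)oxy]-3-methylbutyl}-2,4,6-tris(methoxymethoxy)benzene (racemic) | COCOc1c(Br)c(OCOC)c(C(CC(C)C)O[Si](C)(C)C(C)(C)C)c(OCOC)c1CO[Si](C)(C)C(C)(C)C | intermediate
38 | aryllithium from 37 | COCOc1c([Li])c(OCOC)c(C(CC(C)C)O[Si](C)(C)C(C)(C)C)c(OCOC)c1CO[Si](C)(C)C(C)(C)C | intermediate (not isolated)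
39 | aryl(octahydroazulenyl)methanol from 38 and 24 (3S,5R,8R,8aR; epimers at both benzylic carbinol carbons) | COCOc1c(C(O)[C@@]2(C)CC[C@H]3C2=C[C@H](C(C)(C)OCOC)CC[C@H]3C)c(OCOC)c(C(CC(C)C)O[Si](C)(C)C(C)(C)C)c(OCOC)c1CO[Si](C)(C)C(C)(C)C | intermediate
40 | sodium alkoxide of 39 | COCOc1c(C([O-])[C@@]2(C)CC[C@H]3C2=C[C@H](C(C)(C)OCOC)CC[C@H]3C)c(OCOC)c(C(CC(C)C)O[Si](C)(C)C(C)(C)C)c(OCOC)c1CO[Si](C)(C)C(C)(C)C.[Na+] | intermediate (not isolated)
41 | sodium O-alkyl dithiocarbonate of 39 | COCOc1c(C(OC(=S)[S-])[C@@]2(C)CC[C@H]3C2=C[C@H](C(C)(C)OCOC)CC[C@H]3C)c(OCOC)c(C(CC(C)C)O[Si](C)(C)C(C)(C)C)c(OCOC)c1CO[Si](C)(C)C(C)(C)C.[Na+] | intermediate (not isolated)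
42 | O-alkyl S-methyl dithiocarbonate of 39 | COCOc1c(C(OC(=S)SC)[C@@]2(C)CC[C@H]3C2=C[C@H](C(C)(C)OCOC)CC[C@H]3C)c(OCOC)c(C(CC(C)C)O[Si](C)(C)C(C)(C)C)c(OCOC)c1CO[Si](C)(C)C(C)(C)C | intermediate
43 | deoxygenated bis-silyl ether (3R,5R,8R,8aR; one silyloxy carbon racemic) | COCOc1c(C[C@@]2(C)CC[C@H]3C2=C[C@H](C(C)(C)OCOC)CC[C@H]3C)c(OCOC)c(C(CC(C)C)O[Si](C)(C)C(C)(C)C)c(OCOC)c1CO[Si](C)(C)C(C)(C)C | intermediate
44 | diol (3R,5R,8R,8aR; secondary carbinol epimers) | COCOc1c(C[C@@]2(C)CC[C@H]3C2=C[C@H](C(C)(C)OCOC)CC[C@H]3C)c(OCOC)c(C(O)CC(C)C)c(OCOC)c1CO | intermediate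
45 | 3-{[(3R,5R,8R,8aR)-5-[2-(methoxymethoxy)propan-2-yl]-3,8-dimethyl-1,2,3,5,6,7,8,8a-octahydroazulen-3-yl]methyl}-2,4,6-tris(methoxymethoxy)-5-(3-methylbutanoyl)benzaldehyde | COCOc1c(C[C@@]2(C)CC[C@H]3C2=C[C@H](C(C)(C)OCOC)CC[C@H]3C)c(OCOC)c(C(=O)CC(C)C)c(OCOC)c1C=O | intermediate
46 | 2,4,6-trihydroxy-3-{[(3R,5R,8R,8aR)-5-(2-hydroxypropan-2-yl)-3,8-dimethyl-1,2,3,5,6,7,8,8a-octahydroazulen-3-yl]methyl}-5-(3-methylbutanoyl)benzaldehyde (CNP0583424.1) | CC(C)CC(=O)c1c(O)c(C=O)c(O)c(C[C@@]2(C)CC[C@H]3C2=C[C@H](C(C)(C)O)CC[C@H]3C)c1O | target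

**Step count**
Total steps: 33. Longest linear sequence: 20 steps (steps 1–8, 13–18, 28–33); 20/33 = 0.61. The other branches are steps 9–12 (allylboronate 16) and steps 19–27 (aryl bromide 37).

**Three steps most likely to fail**

Step 13 (allylboration). The boronate carries a fully substituted carbon next to the reacting γ-carbon, so the closed transition state may be slow, and a mismatch with the existing centres may erode selectivity. Fallback, setting out from 15 and 10 and returning at 17: 15 is converted with CBr4/PPh3 into (2E)-1-bromo-4-(methoxymethoxy)-4-methylpent-2-ene F1, and F1 is added to 10 in a Barbier-type Nozaki–Hiyama allylation (CrCl2, THF, Kishi-type chiral sulfonamide ligand). The far more nucleophilic γ-substituted allylchromium species also reacts through a chair transition state to give the anti adduct 17.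

Step 17 (Still–Wittig shift onto a tetrasubstituted alkene). A [1,2] shift or simple protonation of the carbanion may compete when the new bond must form at a fully substituted carbon. Fallback, setting out from 19 and returning at 24: 19 is heated with N,N-dimethylformamide dimethyl acetal (xylene, 150 °C); the alkoxy(amino)carbene formed in situ undergoes the Büchi [2,3] shift with the same suprafacial chirality transfer to give the dimethylamide (3S,5R,8R,8aR)-5-[2-(methoxymethoxy)propan-2-yl]-N,N,3,8-tetramethyl-1,2,3,5,6,7,8,8a-octahydroazulene-3-carboxamide F2, and Cp2Zr(H)Cl reduces F2 directly to aldehyde 24 (steps 16–18 are replaced).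

Step 30 (radical deoxygenation). The benzylic radical sits next to a quaternary carbon bearing a vinyl group and may undergo a 1,2-vinyl shift through a cyclopropylcarbinyl radical; xanthate formation on the crowded carbinol may also be poor. Fallback, setting out from 23 and 37 and returning at 43: 23 is converted (I2, PPh3, imidazole) into the neopentyl iodide (3S,5R,8R,8aR)-3-(iodomethyl)-5-[2-(methoxymethoxy)propan-2-yl]-3,8-dimethyl-1,2,3,5,6,7,8,8a-octahydroazulene F3; t-BuLi at −78 °C gives the corresponding alkyllithium F4, ZnCl2 turns it into the alkylzinc chloride F5, and Negishi coupling of F5 with bromide 37 (Pd(OAc)2, CPhos, THF, 50 °C) gives 43 directly. The benzylic CH2 is formed by cross-coupling, so no benzylic radical or cation ever arises (steps 18 and 28–30 are replaced).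

**Further compounds**
F1 | step 13 | (2E)-1-bromo-4-(methoxymethoxy)-4-methylpent-2-ene | BrC/C=C/C(C)(C)OCOC
F2 | step 17 | (3S,5R,8R,8aR)-5-[2-(methoxymethoxy)propan-2-yl]-N,N,3,8-tetramethyl-1,2,3,5,6,7,8,8a-octahydroazulene-3-carboxamide | C[C@@H]1CC[C@@H](C(C)(C)OCOC)C=C2[C@@](C)(C(=O)N(C)C)CC[C@H]12
F3 | step 30 | (3S,5R,8R,8aR)-3-(iodomethyl)-5-[2-(methoxymethoxy)propan-2-yl]-3,8-dimethyl-1,2,3,5,6,7,8,8a-octahydroazulene | C[C@@H]1CC[C@@H](C(C)(C)OCOC)C=C2[C@@](C)(CI)CC[C@H]12
F4 | step 30 | alkyllithium from F3 (CH2Li in place of CH2I) | C[C@@H]1CC[C@@H](C(C)(C)OCOC)C=C2[C@@](C)(C[Li])CC[C@H]12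
F5 | step 30 | alkylzinc chloride from F4 (CH2ZnCl in place of CH2Li) | C[C@@H]1CC[C@@H](C(C)(C)OCOC)C=C2[C@@](C)(C[Zn]Cl)CC[C@H]12
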